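**Retrosynthetic overview**

1. Curlignan is taken back to its guaiacyl O-benzyl ether, so the last step is a single hydrogenolysis.
2. Feature (benzofuran numbering: O1, C2 carrying guaiacyl ring B, C3 carrying C9H2OH, C3a and C7a in benzoate ring A): removing C9 and cutting O1–C2 erases the dihydrofuran ring and both stereocentres. What remains is a planar (E)-2-hydroxystilbene whose C2 is benzylic to ring B and para to its oxygen, so it can carry positive charge, plus a one-carbon electrophile at the formaldehyde oxidation level.
3. Key disconnection: stilbene plus formaldehyde under a confined chiral Brønsted acid. C3–C9 forms first, then O1–C2 closes the dihydrofuran, the only ring made in the route (rings A and B are bought).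
4. The stilbene is cut at C3a–C3 by a Heck disconnection into methyl 5-iodovanillate (from methyl vanillate) and 4-benzyloxy-3-methoxystyrene (from 2-methoxy-4-vinylphenol).

Key step: step 4

Assumption: formaldehyde is charged as paraformaldehyde and counted as a purchased starting material. Which antipode of the confined acid gives 3R cannot be read from precedent on this substrate class, so both antipodes would be tried on a small scale and the one that leads to (2S,3R)-8 is used.

**Route**

Step 1
Reactants: 1 methyl vanillate (methyl 4-hydroxy-3-methoxybenzoate)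
Product: 2 methyl 4-hydroxy-3-iodo-5-methoxybenzoate
Conditions: NIS (1.05 equiv), CF3CO2H (cat.), MeCN, rt
Reagents that add atoms: N-iodosuccinimide, O=C1CCC(=O)N1I
Why: Electrophilic aromatic iodination, in which the hydroxyl group directs iodine to C5, its only free ortho position (para is held by the ester, the other ortho by methoxy) and the one position meta to the deactivating ester, so a single regioisomer is expected.

Step 2
Reactants: 3 2-methoxy-4-vinylphenol
Product: 4 1-benzyloxy-2-methoxy-4-vinylbenzene
Conditions: BnBr (1.1 equiv), K2CO3, DMF, rt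
Reagents that add atoms: benzyl bromide, BrCc1ccccc1
Why: Williamson ether synthesis, in which the phenoxide formed with K2CO3 is alkylated by benzyl bromide in an SN2 reaction at room temperature, mild enough to leave the polymerisable styrene untouched.

Step 3
Reactants: 2 methyl 4-hydroxy-3-iodo-5-methoxybenzoate; 4 1-benzyloxy-2-methoxy-4-vinylbenzene
Product: 5 methyl 3-[(E)-2-(4-benzyloxy-3-methoxyphenyl)ethenyl]-4-hydroxy-5-methoxybenzoate
Conditions: Pd(OAc)2 (5 mol %), P(o-tol)3 (10 mol %), Et3N, DMF, 90 °C
Reagents that add atoms: none
Why: Mizoroki–Heck reaction, in which zerovalent palladium formed in situ from Pd(OAc)2 and the phosphine inserts into the C–I bond of 2, the aryl group adds to the unsubstituted alkene carbon of 4 and syn β-hydride elimination gives the (E)-stilbene, free ortho-iodophenols being competent partners in this coupling.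

Step 4
Reactants: 5 methyl 3-[(E)-2-(4-benzyloxy-3-methoxyphenyl)ethenyl]-4-hydroxy-5-methoxybenzoate; 6 formaldehyde (charged as paraformaldehyde)
Product: 8 O-benzylcurlignan [methyl (2S,3R)-2-(4-benzyloxy-3-methoxyphenyl)-3-(hydroxymethyl)-7-methoxy-2,3-dihydro-1-benzofuran-5-carboxylate; aryl group trans to CH2OH], via C2 benzylic cation 7 (not isolated)
Conditions: (CH2O)n (1.5 equiv), chiral IDPi acid (5 mol %) of formula (Ar*O2)P(=NSO2CF3)–N=P(NHSO2CF3)(O2Ar*), Ar*O2 = 3,3'-bis[3,5-bis(trifluoromethyl)phenyl]-1,1'-binaphthalene-2,2'-diolate, CHCl3–cyclohexane, −20 °C; then sat. aq. NaHCO3, MeOH, rt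
Reagents that add atoms: formaldehyde (compound 6, released from paraformaldehyde), C=O
Why: Proposed new method: the confined acid protonates formaldehyde inside its chiral pocket and this electrophile bonds to C3 of the stilbene in a strongly asynchronous addition, so that the charge arrives at C2 as cation 7, which the para-benzyloxy group of ring B spreads into a quinoid oxocarbenium ion before O1 closes on C2 and returns its proton to the catalyst anion. The closest known reaction type is the asymmetric intermolecular Prins reaction of aryl olefins with paraformaldehyde under confined imidodiphosphorimidate acids, which ends in 1,3-dioxanes; here an internal phenol takes the place of the second formaldehyde, which has not been shown. The dihydrofuran ring (O1, C2, C3, C3a, C7a) closes in the 5-exo-trig mode, O1 adding to the exocyclic carbon of the quinoid cation. C3 is set by the catalyst, whose pocket decides which alkene face meets formaldehyde, and C2 is set by the substrate, because O1 closes on the face that keeps the aryl group trans to C9 and a cis isomer could re-ionise at C2 under the acid and close again to trans without touching C3. The step needs C9 to bond to C3 and not to C2, which the para-alkoxy donor of ring B secures against a ring A oxygen whose donation is drained by the para ester, and it needs O1 capture to outrun both dioxane formation and plain alkene protonation, for which the five-membered closure, a small excess of formaldehyde and the higher basicity of formaldehyde oxygen relative to the alkene are relied on. Ring A has no free position ortho or para to its hydroxyl, so it cannot be hydroxymethylated, and hemiformals on O1 or O9 are cleaved in the bicarbonate work-up.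

Step 5
Reactants: 8 O-benzylcurlignan
Product: 9 curlignan [methyl (2S,3R)-2-(4-hydroxy-3-methoxyphenyl)-3-(hydroxymethyl)-7-methoxy-2,3-dihydro-1-benzofuran-5-carboxylate]
Conditions: H2 (1 atm), 10% Pd/C, EtOAc, rt, stopped at full conversion
Reagents that add atoms: none
Why: Catalytic hydrogenolysis of an aryl benzyl ether, in which the unhindered primary O–CH2Ph bond should be cleaved on Pd/C at 1 atm in neutral ethyl acetate well before the hindered secondary ring C2–O1 bond, and no stereocentre is touched, so the (2S,3R) configuration of 8 is carried into 9.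

**Compound list**

1 | methyl vanillate (methyl 4-hydroxy-3-methoxybenzoate) | COC(=O)c1ccc(O)c(OC)c1 | starting material
2 | methyl 4-hydroxy-3-iodo-5-methoxybenzoate | COC(=O)c1cc(I)c(O)c(OC)c1 | intermediate
3 | 2-methoxy-4-vinylphenol | C=Cc1ccc(O)c(OC)c1 | starting material
4 | 1-benzyloxy-2-methoxy-4-vinylbenzene | C=Cc1ccc(OCc2ccccc2)c(OC)c1 | intermediate
5 | methyl 3-[(E)-2-(4-benzyloxy-3-methoxyphenyl)ethenyl]-4-hydroxy-5-methoxybenzoate | COC(=O)c1cc(OC)c(O)c(c1)/C=C/c1ccc(OCc2ccccc2)c(OC)c1 | intermediate
6 | formaldehyde (charged as paraformaldehyde) | C=O | starting material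
7 | C2 benzylic cation (ring B quinoid benzyloxocarbenium form, C3 configured as in 8, paired with the catalyst anion) | COC(=O)c1cc(OC)c(O)c(c1)[C@H](CO)[CH+]c1ccc(OCc2ccccc2)c(OC)c1 | intermediate
8 | O-benzylcurlignan, methyl (2S,3R)-2-(4-benzyloxy-3-methoxyphenyl)-3-(hydroxymethyl)-7-methoxy-2,3-dihydro-1-benzofuran-5-carboxylate | COC(=O)c1cc(OC)c2c(c1)[C@H](CO)[C@@H](c1ccc(OCc3ccccc3)c(OC)c1)O2 | intermediate
9 | curlignan, methyl (2S,3R)-2-(4-hydroxy-3-methoxyphenyl)-3-(hydroxymethyl)-7-methoxy-2,3-dihydro-1-benzofuran-5-carboxylate | COC(=O)c1cc(OC)c2c(c1)[C@H](CO)[C@@H](c1ccc(O)c(OC)c1)O2 | target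

**Step count and risks**

Total steps: 5. Longest linear sequence: 4 steps (step 1 or step 2, then steps 3, 4 and 5).

Steps most likely to fail:

1. Step 4 (proposed new method). What may go wrong:
   - protonation of the alkene and closure of O1 without uptake of C9;
   - capture of the C2 cation by a second formaldehyde unit in place of O1 (1,3-dioxane formation);
   - poor facial selectivity at C3.

   Fallback by known chemistry, setting out from 2 and coming back to the route at 8: the ring is built by an asymmetric rhodium carbene C–H insertion.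
   - Mitsunobu etherification of 2 with purchased 4-benzyloxy-3-methoxybenzyl alcohol (PPh3, diisopropyl azodicarboxylate, THF) should give methyl 4-[(4-benzyloxy-3-methoxyphenyl)methoxy]-3-iodo-5-methoxybenzoate F1.
   - Palladium-catalysed coupling of the aryl iodide with methyl diazoacetate (Pd(PPh3)4, Ag2CO3, Et3N, toluene, rt) should give methyl 4-[(4-benzyloxy-3-methoxyphenyl)methoxy]-3-(1-diazo-2-methoxy-2-oxoethyl)-5-methoxybenzoate F2.
   - With Rh2(PTTL)4 (PTTL = N-phthaloyl-tert-leucinate, the antipode that sets C2 as S) in toluene at −60 °C, the carbene should insert into the benzylic ether C–H bond five atoms away. This should give the cis diester, dimethyl (2S,3R)-2-(4-benzyloxy-3-methoxyphenyl)-7-methoxy-2,3-dihydro-1-benzofuran-3,5-dicarboxylate F3.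
   - NaOMe in MeOH at 0 °C should epimerise C3, alpha to the ester, to the trans isomer, dimethyl (2S,3S)-2-(4-benzyloxy-3-methoxyphenyl)-7-methoxy-2,3-dihydro-1-benzofuran-3,5-dicarboxylate F4.
   - LiBH4 in THF at 0 °C should reduce the aliphatic C3 ester in preference to the C5 benzoate, which is deactivated by the para oxygen O1, and give 8.

2. Step 5. What may go wrong: over-reduction, in which hydrogenolysis also opens the benzylic C2–O1 bond of the dihydrofuran.

   Fallback, setting out from 3 and coming back at 9: the guaiacyl oxygen is carried as a silyl ether, so that no reductive step is needed.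
   - Silylation of 3 (i-Pr3SiCl, imidazole, DMF) should give triisopropyl(2-methoxy-4-vinylphenoxy)silane F5.
   - Heck coupling with 2 under the conditions of step 3 should give methyl 4-hydroxy-3-methoxy-5-[(E)-2-(3-methoxy-4-triisopropylsilyloxyphenyl)ethenyl]benzoate F6.
   - The Prins step under the conditions of step 4 should give methyl (2S,3R)-3-(hydroxymethyl)-7-methoxy-2-(3-methoxy-4-triisopropylsilyloxyphenyl)-2,3-dihydro-1-benzofuran-5-carboxylate F7.
   - n-Bu4NF buffered with AcOH in THF at 0 °C should then release 9.

3. Step 3. What may go wrong: arylation at the internal carbon of the electron-rich styrene, and slow turnover through binding of the ortho-phenoxide to palladium.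

   Fallback, setting out from 4 and coming back at 5: the alkene geometry and the point of attachment are fixed beforehand in a boron partner.
   - Cross-metathesis of 4 with vinylboronic acid pinacol ester (second-generation Grubbs catalyst, (H2IMes)(PCy3)Cl2Ru=CHPh, CH2Cl2, 40 °C) should give 2-[(E)-2-(4-benzyloxy-3-methoxyphenyl)ethenyl]-4,4,5,5-tetramethyl-1,3,2-dioxaborolane F8.
   - Suzuki–Miyaura coupling of F8 with 2 (Pd(PPh3)4, K2CO3, dioxane–H2O, 80 °C) should give 5 with the (E) geometry retained.

**Further compounds**

F1 | step 4 | methyl 4-[(4-benzyloxy-3-methoxyphenyl)methoxy]-3-iodo-5-methoxybenzoate | COC(=O)c1cc(I)c(OCc2ccc(OCc3ccccc3)c(OC)c2)c(OC)c1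
F2 | step 4 | methyl 4-[(4-benzyloxy-3-methoxyphenyl)methoxy]-3-(1-diazo-2-methoxy-2-oxoethyl)-5-methoxybenzoate | COC(=O)C(=[N+]=[N-])c1cc(C(=O)OC)cc(OC)c1OCc1ccc(OCc2ccccc2)c(OC)c1
F3 | step 4 | dimethyl (2S,3R)-2-(4-benzyloxy-3-methoxyphenyl)-7-methoxy-2,3-dihydro-1-benzofuran-3,5-dicarboxylate (cis) | COC(=O)c1cc(OC)c2c(c1)[C@@H](C(=O)OC)[C@@H](c1ccc(OCc3ccccc3)c(OC)c1)O2
F4 | step 4 | dimethyl (2S,3S)-2-(4-benzyloxy-3-methoxyphenyl)-7-methoxy-2,3-dihydro-1-benzofuran-3,5-dicarboxylate (trans) | COC(=O)c1cc(OC)c2c(c1)[C@H](C(=O)OC)[C@@H](c1ccc(OCc3ccccc3)c(OC)c1)O2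
F5 | step 5 | triisopropyl(2-methoxy-4-vinylphenoxy)silane | C=Cc1ccc(O[Si](C(C)C)(C(C)C)C(C)C)c(OC)c1
F6 | step 5 | methyl 4-hydroxy-3-methoxy-5-[(E)-2-(3-methoxy-4-triisopropylsilyloxyphenyl)ethenyl]benzoate | COC(=O)c1cc(OC)c(O)c(c1)/C=C/c1ccc(O[Si](C(C)C)(C(C)C)C(C)C)c(OC)c1
F7 | step 5 | methyl (2S,3R)-3-(hydroxymethyl)-7-methoxy-2-(3-methoxy-4-triisopropylsilyloxyphenyl)-2,3-dihydro-1-benzofuran-5-carboxylate | COC(=O)c1cc(OC)c2c(c1)[C@H](CO)[C@@H](c1ccc(O[Si](C(C)C)(C(C)C)C(C)C)c(OC)c1)O2
F8 | step 3 | 2-[(E)-2-(4-benzyloxy-3-methoxyphenyl)ethenyl]-4,4,5,5-tetramethyl-1,3,2-dioxaborolane | COc1cc(/C=C/B2OC(C)(C)C(C)(C)O2)ccc1OCc1ccccc1
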